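The route rests on the C8–C15 disconnection. C8 is the α-carbon of the C7 lactone carbonyl and C15 is allylic to the C16=C17 methylene, so ring D (C8, C15, C16, C13, C14) is closed last by intramolecular C-alkylation of the lactone enolate with a 2-(chloromethyl)allyl group on C13. This single operation sets the C8 quaternary stereocentre and completes the bicyclo[3.2.1]octane with its exocyclic methylene. The precursor is a tricyclic lactone (ring A, spiro δ-lactone, ring C) built from a Diels–Alder-derived ring A, an auxiliary-made C11–C14 fragment bearing an isopropenyl group and a 6-endo radical cyclization; C15 oxidation finishes the enone.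

Key step: step 18

Remark: atom numbers are ent-kaurane numbers (C1–C20); α is the face of ring A that carries C20. TBS = tert-butyldimethylsilyl, TES = triethylsilyl, TBDPS = tert-butyldiphenylsilyl.
Assumption: the (R)-configured oxazaborolidinium catalyst of step 3 is taken to give 6 in the configuration drawn; if the sense of induction is opposite, its mirror image is used.
Remark: C8 in 23, 24, 27 and 28 and C15 in 32 are epimer mixtures of no consequence and are left unassigned.

Step 1
Reactants: 1 (tert-butyldimethylsilyloxy)acetaldehyde; 2 1-(triphenylphosphoranylidene)propan-2-one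
Product: 3 (E)-5-(tert-butyldimethylsilyloxy)pent-3-en-2-one
Conditions: CH2Cl2, 23 °C
Reagents that add atoms: none
Why: Wittig olefination with a stabilised acyl ylide should give the (E)-enone that holds C6, C5, C10, C1 and C2.

Step 2
Reactants: 3 (E)-5-(tert-butyldimethylsilyloxy)pent-3-en-2-one
Product: 4 (E)-5-(tert-butyldimethylsilyloxy)-2-(triethylsilyloxy)penta-1,3-diene
Conditions: TESOTf, Et3N, Et2O, −78 → 0 °C
Reagents that add atoms: triethylsilyl triflate CC[Si](CC)(CC)OS(=O)(=O)C(F)(F)F
Why: Soft enolisation of the methyl ketone (its only α-CH) should give the cross-conjugated 2-silyloxy diene with the (E)-alkene intact.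

Step 3
Reactants: 4 (E)-5-(tert-butyldimethylsilyloxy)-2-(triethylsilyloxy)penta-1,3-diene; 5 methacrolein
Product: 6 ring A aldehyde (cyclohexene silyl enol ether, CHO cis to CH2OTBS)
Conditions: (R)-3,3-diphenyl-1-(o-tolyl)tetrahydro-1H,3H-pyrrolo[1,2-c][1,3,2]oxazaborole (20 mol %), Tf2NH (18 mol %), CH2Cl2, −78 °C
Reagents that add atoms: none
Why: Catalytic asymmetric Diels–Alder reaction in which the 2-silyloxy and 4-alkyl groups of the diene both direct its CH2 terminus to the β-carbon of methacrolein, the endo (formyl) transition state places CHO cis to CH2OTBS (C4 and C5 set together), and the chiral oxazaborolidinium ion selects the enantioface.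

Step 4
Reactants: 6 ring A aldehyde
Product: 7 ring A primary alcohol (C19 hydroxyl)
Conditions: i-Bu2AlH, CH2Cl2, −78 °C; Rochelle salt work-up
Reagents that add atoms: none
Why: Aprotic 1,2-reduction of the neopentyl aldehyde should leave the triethylsilyl enol ether untouched.

Step 5
Reactants: 7 ring A primary alcohol
Product: 8 O19-TBDPS ether
Conditions: TBDPSCl, imidazole, DMAP (cat.), DMF, 40 °C
Reagents that add atoms: tert-butyldiphenylsilyl chloride CC(C)(C)[Si](Cl)(c1ccccc1)c1ccccc1
Why: Silylation under non-acidic conditions spares the enol ether and marks O19 with the one group that is removed last.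

Step 6
Reactants: 8 O19-TBDPS ether; 9 2,2,2-trifluoroethyl formate
Product: 10 ring A 2-formyl ketone (C1 ketone, formyl C20 on C10)
Conditions: MeLi, THF, 0 → 23 °C; then 9, −78 °C; aq. NH4Cl
Reagents that add atoms: none
Why: MeLi cleaves the triethylsilyl enol ether to the regiodefined C1/C10 lithium enolate, and its Claisen-type C-formylation with the activated formate installs C20 on C10 without scrambling to C2.

Step 7
Reactants: 10 ring A 2-formyl ketone; 11 methyl acrylate
Product: 12 C10-quaternary keto aldehyde ester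
Conditions: DBU (0.2 equiv), MeCN, 23 °C
Reagents that add atoms: none
Why: Michael addition of the 1,3-dicarbonyl enolate, with the acrylate approaching C10 on the β face opposite the α-oriented CH2OTBS at C5 and CH2OTBDPS at C4, should set the C10 quaternary centre with C20 α and C9 β.

Step 8
Reactants: 12 C10-quaternary keto aldehyde ester
Product: 14 1α-hydroxy spirolactone, via diol ester 13 (not isolated)
Conditions: NaBH4, MeOH/THF, −40 → 0 °C; AcOH; then PPTS (cat.), PhMe, 50 °C
Reagents that add atoms: none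
Why: Borohydride reduces the aldehyde and then the ketone, adding to C1 axially from the β face away from the axial C20 group to give the equatorial 1α-alcohol, and the primary C20 hydroxyl lactonises onto the ester faster than the hindered secondary C1 hydroxyl.

Step 9
Reactants: 14 1α-hydroxy spirolactone
Product: 15 1α-triethylsilyloxy spirolactone
Conditions: TESOTf, 2,6-lutidine, CH2Cl2, −78 → 0 °C
Reagents that add atoms: triethylsilyl triflate CC[Si](CC)(CC)OS(=O)(=O)C(F)(F)F
Why: The silyl triflate caps the hindered secondary alcohol at once, which also blocks migration of the lactone acyl group to O1.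

Step 10
Reactants: 16 (S)-4-benzyl-2-oxazolidinone; 17 3-methylbut-2-enoyl chloride
Product: 18 (S)-4-benzyl-3-(3-methylbut-2-enoyl)oxazolidin-2-one
Conditions: n-BuLi, THF, −78 °C; then 17
Reagents that add atoms: none
Why: N-acylation of the lithiated oxazolidinone by the acid chloride.

Step 11
Reactants: 18 (S)-4-benzyl-3-(3-methylbut-2-enoyl)oxazolidin-2-one; 19 2-chloroethyl trifluoromethanesulfonate
Product: 20 (S)-4-benzyl-3-[(S)-2-(2-chloroethyl)-3-methylbut-3-enoyl]oxazolidin-2-one
Conditions: NaN(SiMe3)2, THF, −78 °C; then 19, −78 → −50 °C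
Reagents that add atoms: none
Why: Deconjugative oxazolidinone-auxiliary alkylation, in which γ-deprotonation gives the (Z)-dienolate and the primary triflate (chloride untouched) reacts at the α-carbon on the face opposite the benzyl group, should set C13 as (S).

Step 12
Reactants: 20 (S)-4-benzyl-3-[(S)-2-(2-chloroethyl)-3-methylbut-3-enoyl]oxazolidin-2-one
Product: 21 (S)-2-(2-chloroethyl)-3-methylbut-3-en-1-ol
Conditions: LiBH4, MeOH (1 equiv), Et2O, 0 °C
Reagents that add atoms: none
Why: Reductive cleavage of the imide gives the primary alcohol (C14) without touching C13, the alkene or the alkyl chloride.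

Step 13
Reactants: 15 1α-triethylsilyloxy spirolactone; 21 (S)-2-(2-chloroethyl)-3-methylbut-3-en-1-ol
Product: 23 C8-alkylated spirolactone, via triflate 22 (not isolated)
Conditions: 21, Tf2O, 2,6-lutidine, CH2Cl2, −78 °C; 15, LiN(i-Pr)2, THF, −78 °C, then 22, −78 → −40 °C
Reagents that add atoms: none
Why: Enolate alkylation in which the lithium enolate of the lactone attacks the primary triflate far faster than the primary chloride, forming C8–C14.

Step 14
Reactants: 23 C8-alkylated spirolactone
Product: 25 C8=C9 unsaturated lactone chloride, via selenide 24 (not isolated)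
Conditions: KN(SiMe3)2, THF, −78 °C; PhSeBr; then H2O2, pyridine, CH2Cl2, 0 → 23 °C
Reagents that add atoms: none
Why: α-Selenenylation at −78 °C (too cold for the enolate to displace the remote chloride) and selenoxide syn-elimination toward C9 should give the endocyclic unsaturated lactone.

Step 15
Reactants: 25 C8=C9 unsaturated lactone chloride
Product: 26 C8=C9 unsaturated lactone iodide
Conditions: NaI, acetone, reflux
Reagents that add atoms: sodium iodide [Na+].[I-]
Why: Finkelstein exchange turns the primary chloride at C11 into the iodide needed for radical generation.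

Step 16
Reactants: 26 C8=C9 unsaturated lactone iodide
Product: 27 tricyclic lactone with 13-isopropenyl group (ring C closed)
Conditions: Bu3SnH, AIBN, PhH (0.01 M), 80 °C, slow addition
Reagents that add atoms: none
Why: Giese-type 6-endo-trig cyclisation of the C11 radical onto C9 (the isopropenyl group offers no 5-exo path) through a chair transition state with the C13 isopropenyl group and C10 equatorial should set C9 trans to C13, after which the C8 radical is reduced by the stannane.

Step 17
Reactants: 27 tricyclic lactone with 13-isopropenyl group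
Product: 28 tricyclic lactone with 13-[2-(chloromethyl)vinyl] group
Conditions: Ca(OCl)2, solid CO2, CH2Cl2/H2O, 0 °C
Reagents that add atoms: calcium hypochlorite [Ca+2].[O-]Cl.[O-]Cl
Why: Ene-type chlorination by hypochlorous acid attacks the only alkene at its CH2 terminus and loses a methyl proton, giving the allylic chloride without touching C13.

Step 18
Reactants: 28 tricyclic lactone with 13-[2-(chloromethyl)vinyl] group
Product: 29 tetracyclic lactone (ring D closed, 16-methylene)
Conditions: KN(SiMe3)2, THF (0.01 M), −78 → 0 °C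
Reagents that add atoms: none
Why: KN(SiMe3)2 removes the single α-hydrogen at C8 (both C8 epimers converge on one planar potassium lactone enolate) and, after ring C flips to the chair that holds the C13 side chain and C10 axial, C8 attacks C15 and expels chloride. The closest known reaction type is the intramolecular C-alkylation of an ester enolate by an allylic halide, long used to bridge six-membered rings into bicyclo[3.2.1]octanes. Ring D (C8–C15–C16–C13–C14) closes in the 5-exo-tet mode; an SN2′ attack at C17 would give the same compound because both allyl termini are CH2 groups on C16. The new C8 quaternary stereocentre is controlled by C13: the one-carbon bridge C14 allows the new bond only on the face of ring C that carries the C13 side chain, trans to the C9–C10 bond as in the target. The step needs C- over O-alkylation and intra- over intermolecular reaction, which the five-membered transition state, the absence of any other acidic C–H and dilution secure.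

Step 19
Reactants: 29 tetracyclic lactone
Product: 30 1α,6-diol
Conditions: HF·pyridine, pyridine, THF, 0 → 23 °C
Reagents that add atoms: none
Why: Buffered HF removes the primary TBS and secondary TES ethers while the TBDPS ether at O19 survives (selective desilylation).

Step 20
Reactants: 30 1α,6-diol
Product: 31 1α,6-diacetate
Conditions: Ac2O, DMAP (cat.), pyridine, 23 °C
Reagents that add atoms: acetic anhydride CC(=O)OC(C)=O
Why: DMAP-catalysed acetylation of both free hydroxyls; O19 stays protected.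

Step 21
Reactants: 31 1α,6-diacetate
Product: 32 15-hydroxy-16-methylene lactone
Conditions: SeO2 (0.3 equiv), t-BuOOH, CH2Cl2, 23 °C
Reagents that add atoms: selenium dioxide O=[Se]=O; tert-butyl hydroperoxide CC(C)(C)OO
Why: Allylic oxidation (ene reaction, then [2,3]-shift) occurs at C15, the only allylic CH2, because the bridgehead C13–H cannot take part.

Step 22
Reactants: 32 15-hydroxy-16-methylene lactone
Product: 33 O19-TBDPS isodojaponin D
Conditions: DMP, CH2Cl2, 0 → 23 °C
Reagents that add atoms: none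
Why: Dess–Martin oxidation of the allylic alcohol gives the α-methylene cyclopentanone under non-basic conditions.

Step 23
Reactants: 33 O19-TBDPS isodojaponin D
Product: 34 isodojaponin D
Conditions: Bu4NF, AcOH (1:1), THF, 23 °C
Reagents that add atoms: none
Why: Buffered fluoride cleaves the TBDPS ether without acetate migration or conjugate addition to the enone.

Compound list
1 | (tert-butyldimethylsilyloxy)acetaldehyde | O=CCO[Si](C)(C)C(C)(C)C | starting material
2 | 1-(triphenylphosphoranylidene)propan-2-one | CC(=O)C=P(c1ccccc1)(c1ccccc1)c1ccccc1 | starting material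
3 | (E)-5-(tert-butyldimethylsilyloxy)pent-3-en-2-one | CC(=O)/C=C/CO[Si](C)(C)C(C)(C)C | intermediate
4 | (E)-5-(tert-butyldimethylsilyloxy)-2-(triethylsilyloxy)penta-1,3-diene | C=C(O[Si](CC)(CC)CC)/C=C/CO[Si](C)(C)C(C)(C)C | intermediate
5 | methacrolein (2-methylprop-2-enal) | CC(=C)C=O | starting material
6 | (1R,2S)-2-[(tert-butyldimethylsilyloxy)methyl]-1-methyl-4-(triethylsilyloxy)cyclohex-3-ene-1-carbaldehyde (ring A; CHO cis to CH2OTBS) | O=C[C@]1(C)CCC(O[Si](CC)(CC)CC)=C[C@@H]1CO[Si](C)(C)C(C)(C)C | intermediate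
7 | [(1R,2S)-2-[(tert-butyldimethylsilyloxy)methyl]-1-methyl-4-(triethylsilyloxy)cyclohex-3-en-1-yl]methanol | OC[C@]1(C)CCC(O[Si](CC)(CC)CC)=C[C@@H]1CO[Si](C)(C)C(C)(C)C | intermediate
8 | tert-butyldiphenylsilyl ether of 7 (O19-TBDPS) | CC(C)(C)[Si](c1ccccc1)(c1ccccc1)OC[C@]1(C)CCC(O[Si](CC)(CC)CC)=C[C@@H]1CO[Si](C)(C)C(C)(C)C | intermediate
9 | 2,2,2-trifluoroethyl formate | O=COCC(F)(F)F | starting material
10 | ring A 2-formyl ketone: C1 ketone, formyl (C20) on C10 (drawn as keto aldehyde, present as the hydroxymethylene enol, C10 unassigned), 4β-methyl, 4α-CH2OTBDPS, 5α-CH2OTBS | O=CC1C(=O)CC[C@@](C)(CO[Si](c2ccccc2)(c2ccccc2)C(C)(C)C)[C@H]1CO[Si](C)(C)C(C)(C)C | intermediate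
11 | methyl acrylate | C=CC(=O)OC | starting material
12 | methyl 3-(ring A C10)propanoate: C1 ketone, C10 quaternary with α-CHO (C20) and β-CH2CH2CO2Me (C9, C8, C7) | COC(=O)CC[C@]1(C=O)C(=O)CC[C@@](C)(CO[Si](c2ccccc2)(c2ccccc2)C(C)(C)C)[C@H]1CO[Si](C)(C)C(C)(C)C | intermediate
13 | diol ester: 1α-OH, C20 CH2OH, methyl ester | COC(=O)CC[C@]1(CO)[C@@H](O)CC[C@@](C)(CO[Si](c2ccccc2)(c2ccccc2)C(C)(C)C)[C@H]1CO[Si](C)(C)C(C)(C)C | intermediate
14 | 1α-hydroxy spirolactone (δ-lactone C20H2–O–C7(=O)–C8H2–C9H2, spiro at C10 of ring A) | O=C1CC[C@]2(CO1)[C@@H](O)CC[C@@](C)(CO[Si](c3ccccc3)(c3ccccc3)C(C)(C)C)[C@H]2CO[Si](C)(C)C(C)(C)C | intermediate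
15 | 1α-triethylsilyloxy spirolactone | O=C1CC[C@]2(CO1)[C@@H](O[Si](CC)(CC)CC)CC[C@@](C)(CO[Si](c3ccccc3)(c3ccccc3)C(C)(C)C)[C@H]2CO[Si](C)(C)C(C)(C)C | intermediate
16 | (S)-4-benzyl-2-oxazolidinone | O=C1OC[C@H](Cc2ccccc2)N1 | starting material
17 | 3-methylbut-2-enoyl chloride | CC(C)=CC(Cl)=O | starting material
18 | (S)-4-benzyl-3-(3-methylbut-2-enoyl)oxazolidin-2-one | CC(C)=CC(=O)N1[C@@H](Cc2ccccc2)COC1=O | intermediate
19 | 2-chloroethyl trifluoromethanesulfonate | ClCCOS(=O)(=O)C(F)(F)F | starting material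
20 | (S)-4-benzyl-3-[(S)-2-(2-chloroethyl)-3-methylbut-3-enoyl]oxazolidin-2-one | O=C1OC[C@H](Cc2ccccc2)N1C(=O)[C@@H](CCCl)C(C)=C | intermediate
21 | (S)-2-(2-chloroethyl)-3-methylbut-3-en-1-ol (C14, C13, C12, C11 and the isopropenyl carbons C15–C17) | OC[C@@H](CCCl)C(C)=C | intermediate
22 | trifluoromethanesulfonate of 21 | O=S(=O)(OC[C@@H](CCCl)C(C)=C)C(F)(F)F | intermediate
23 | spirolactone 15 alkylated at C8 with the C14–C11 chain (C8 epimers) | O=C1C(C[C@@H](CCCl)C(C)=C)C[C@]2(CO1)[C@@H](O[Si](CC)(CC)CC)CC[C@@](C)(CO[Si](c3ccccc3)(c3ccccc3)C(C)(C)C)[C@H]2CO[Si](C)(C)C(C)(C)C | intermediate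
24 | C8 phenylselenide of 23 | O=C1C([Se]c4ccccc4)(C[C@@H](CCCl)C(C)=C)C[C@]2(CO1)[C@@H](O[Si](CC)(CC)CC)CC[C@@](C)(CO[Si](c3ccccc3)(c3ccccc3)C(C)(C)C)[C@H]2CO[Si](C)(C)C(C)(C)C | intermediate
25 | C8=C9 unsaturated spirolactone with the C8 side chain ending in C11–Cl | O=C1C(C[C@@H](CCCl)C(C)=C)=C[C@]2(CO1)[C@@H](O[Si](CC)(CC)CC)CC[C@@](C)(CO[Si](c3ccccc3)(c3ccccc3)C(C)(C)C)[C@H]2CO[Si](C)(C)C(C)(C)C | intermediate
26 | C11 iodide corresponding to 25 | O=C1C(C[C@@H](CCI)C(C)=C)=C[C@]2(CO1)[C@@H](O[Si](CC)(CC)CC)CC[C@@](C)(CO[Si](c3ccccc3)(c3ccccc3)C(C)(C)C)[C@H]2CO[Si](C)(C)C(C)(C)C | intermediate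
27 | tricyclic lactone (ring A, spiro δ-lactone, ring C) with 13-isopropenyl, 9β-H, C8–H unassigned | C=C(C)[C@@H]1CC[C@H]2[C@]3(COC(=O)C2C1)[C@@H](O[Si](CC)(CC)CC)CC[C@@](C)(CO[Si](c4ccccc4)(c4ccccc4)C(C)(C)C)[C@H]3CO[Si](C)(C)C(C)(C)C | intermediate
28 | tricyclic lactone with 13-[3-chloroprop-1-en-2-yl] group | C=C(CCl)[C@@H]1CC[C@H]2[C@]3(COC(=O)C2C1)[C@@H](O[Si](CC)(CC)CC)CC[C@@](C)(CO[Si](c4ccccc4)(c4ccccc4)C(C)(C)C)[C@H]3CO[Si](C)(C)C(C)(C)C | intermediate
29 | tetracyclic 7,20-lactone with ring D closed (C15 H2, 16-methylene), 1α-OTES, 6-OTBS, 19-OTBDPS | C=C1C[C@]23C[C@H]1CC[C@H]2[C@]1(COC3=O)[C@@H](O[Si](CC)(CC)CC)CC[C@@](C)(CO[Si](c4ccccc4)(c4ccccc4)C(C)(C)C)[C@H]1CO[Si](C)(C)C(C)(C)C | intermediate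
30 | 1α,6-diol of 29 (19-OTBDPS) | C=C1C[C@]23C[C@H]1CC[C@H]2[C@]1(COC3=O)[C@@H](O)CC[C@@](C)(CO[Si](c4ccccc4)(c4ccccc4)C(C)(C)C)[C@H]1CO | intermediate
31 | 1α,6-diacetate (19-OTBDPS) | C=C1C[C@]23C[C@H]1CC[C@H]2[C@]1(COC3=O)[C@@H](OC(C)=O)CC[C@@](C)(CO[Si](c4ccccc4)(c4ccccc4)C(C)(C)C)[C@H]1COC(C)=O | intermediate
32 | 15-hydroxy derivative of 31 (C15 epimers) | C=C1C(O)[C@]23C[C@H]1CC[C@H]2[C@]1(COC3=O)[C@@H](OC(C)=O)CC[C@@](C)(CO[Si](c4ccccc4)(c4ccccc4)C(C)(C)C)[C@H]1COC(C)=O | intermediate
33 | 19-O-TBDPS isodojaponin D | C=C1C(=O)[C@]23C[C@H]1CC[C@H]2[C@]1(COC3=O)[C@@H](OC(C)=O)CC[C@@](C)(CO[Si](c4ccccc4)(c4ccccc4)C(C)(C)C)[C@H]1COC(C)=O | intermediate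
34 | isodojaponin D | C=C1C(=O)[C@]23C[C@H]1CC[C@H]2[C@]1(COC3=O)[C@@H](OC(C)=O)CC[C@@](C)(CO)[C@H]1COC(C)=O | target

Total step count: 23 steps. Longest linear sequence: 20 steps (steps 1–9, then 13–23); steps 10–12 make the side fragment.

Steps most likely to fail

Step 18. The enolate may fail to reach C15, because ring C must first flip into the chair with the C13 side chain and C10 axial; slow closure would let intermolecular alkylation or loss of the allylic chloride take over. Fallback from 28: LiN(i-Pr)2, TBSCl and HMPA (THF, −78 °C) should give the tert-butyldimethylsilyl ketene acetal F1. Pd2(dba)3, dppe and Bu4N[Ph3SiF2] (THF, 23 °C) then ionise the allylic chloride to a π-allyl complex (zerovalent palladium inserts into the C–Cl bond), which the fluoride-released enolate attacks in a Tsuji–Trost allylation. This closes ring D on a soft electrophile and rejoins the route at 29.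

Step 16. The C11 radical may add to the wrong face of C9, or take hydrogen from the stannane before the slow 6-endo closure next to the quaternary C10. Fallback from 26: Kornblum oxidation (DMSO, NaHCO3, 80 °C) should give the C11 aldehyde F2. SmI2, LiBr and t-BuOH (THF, −78 °C) then effect a ketyl–olefin cyclisation, in which samarium chelates the aldehyde and lactone oxygens, to give the 11-hydroxy tricyclic lactone F3. Thiocarbonyldiimidazole (DMAP, CH2Cl2) gives the thiocarbonyl imidazolide F4, and Barton–McCombie deoxygenation (Bu3SnH, AIBN, PhMe, 100 °C) rejoins the route at 27.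

Step 14. The selenoxide may eliminate toward C14 and give the exocyclic alkylidene lactone in place of the C8=C9 isomer. Fallback from 15: LiN(i-Pr)2 and PhSeBr (THF, −78 °C) give the α-selenide F5, which is not isolated; its oxidation with H2O2 can eliminate only into the ring and should give the unsubstituted unsaturated spirolactone F6. I2 and pyridine (CH2Cl2) then give the α-iodo unsaturated lactone F7. Separately, 21 is converted into the primary iodide F8 (I2, PPh3, imidazole) and then the alkylzinc iodide F9 (Zn dust, LiCl, THF). Negishi coupling of F7 with F9 (PdCl2(dppf), THF, 50 °C) fixes the alkene position and rejoins the route at 25.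

Further compounds
F1 | step 18 | tert-butyldimethylsilyl ketene acetal of 28 (C7(OTBS)=C8) | C=C(CCl)[C@@H]1CC[C@H]2[C@]3(COC(O[Si](C)(C)C(C)(C)C)=C2C1)[C@@H](O[Si](CC)(CC)CC)CC[C@@](C)(CO[Si](c4ccccc4)(c4ccccc4)C(C)(C)C)[C@H]3CO[Si](C)(C)C(C)(C)C
F2 | step 16 | C11 aldehyde corresponding to 26 | O=C1C(C[C@@H](CC=O)C(C)=C)=C[C@]2(CO1)[C@@H](O[Si](CC)(CC)CC)CC[C@@](C)(CO[Si](c3ccccc3)(c3ccccc3)C(C)(C)C)[C@H]2CO[Si](C)(C)C(C)(C)C
F3 | step 16 | 11-hydroxy derivative of 27 (C11 and C8 unassigned) | C=C(C)[C@@H]1CC(O)[C@H]2[C@]3(COC(=O)C2C1)[C@@H](O[Si](CC)(CC)CC)CC[C@@](C)(CO[Si](c4ccccc4)(c4ccccc4)C(C)(C)C)[C@H]3CO[Si](C)(C)C(C)(C)C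
F4 | step 16 | 11-O-(imidazol-1-ylthiocarbonyl) derivative of F3 | C=C(C)[C@@H]1CC(OC(=S)n5ccnc5)[C@H]2[C@]3(COC(=O)C2C1)[C@@H](O[Si](CC)(CC)CC)CC[C@@](C)(CO[Si](c4ccccc4)(c4ccccc4)C(C)(C)C)[C@H]3CO[Si](C)(C)C(C)(C)C
F5 | step 14 | C8 phenylselenide of 15 | O=C1C([Se]c4ccccc4)C[C@]2(CO1)[C@@H](O[Si](CC)(CC)CC)CC[C@@](C)(CO[Si](c3ccccc3)(c3ccccc3)C(C)(C)C)[C@H]2CO[Si](C)(C)C(C)(C)C
F6 | step 14 | C8=C9 unsaturated spirolactone without C8 substituent | O=C1C=C[C@]2(CO1)[C@@H](O[Si](CC)(CC)CC)CC[C@@](C)(CO[Si](c3ccccc3)(c3ccccc3)C(C)(C)C)[C@H]2CO[Si](C)(C)C(C)(C)C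
F7 | step 14 | 8-iodo C8=C9 unsaturated spirolactone | O=C1C(I)=C[C@]2(CO1)[C@@H](O[Si](CC)(CC)CC)CC[C@@](C)(CO[Si](c3ccccc3)(c3ccccc3)C(C)(C)C)[C@H]2CO[Si](C)(C)C(C)(C)C
F8 | step 14 | (S)-5-chloro-3-(iodomethyl)-2-methylpent-1-ene | IC[C@@H](CCCl)C(C)=C
F9 | step 14 | alkylzinc iodide from F8 | I[Zn]C[C@@H](CCCl)C(C)=C
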